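**Retrosynthetic overview**
1. The target is the mono-acetate of the C2-symmetric (3R,5R)-1,7-bis(4-hydroxyphenyl)heptane-3,5-diol. The two hydroxyls are homotopic, so any mono-acetylation (and any later 1,3-acyl shift) gives the same compound.
2. The phenols are carried as benzyl ethers and freed last by hydrogenolysis, which spares the acetate; the mono-acetate comes from the diol by opening a cyclic orthoacetate.
3. Both stereocentres are set in one operation by Ru-(R)-BINAP hydrogenation of the 1,3-diketone to the anti (3R,5R)-diol.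
4. The diketone is made by forming C4-C5 in a crossed Claisen condensation between the kinetic enolate of 4-[4-(benzyloxy)phenyl]butan-2-one and methyl 3-[4-(benzyloxy)phenyl]propanoate.
5. No ring is constructed: both benzene rings come with the building blocks, and the only ring made is the transient 1,3-dioxane orthoester.

Assumption: common reagents (benzyl bromide, commercial LDA solution, trimethyl orthoacetate, the Ru and Pd catalysts) are bought and appear on the Conditions/Reagents lines without a compound number.

**Route**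

Step 1
Reactants: 1 4-(4-hydroxyphenyl)butan-2-one
Product: 2 4-[4-(benzyloxy)phenyl]butan-2-one
Conditions: BnBr (1.1 equiv), K2CO3 (1.5 equiv), acetone, reflux, 12 h
Reagents that add atoms: benzyl bromide, BrCc1ccccc1
Why: Williamson ether synthesis: K2CO3 deprotonates only the phenol (far more acidic than the ketone α-H) and the phenoxide displaces bromide by SN2; no stereocentre.

Step 2
Reactants: 3 methyl 3-(4-hydroxyphenyl)propanoate
Product: 4 methyl 3-[4-(benzyloxy)phenyl]propanoate
Conditions: BnBr (1.1 equiv), K2CO3 (1.5 equiv), acetone, reflux, 12 h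
Reagents that add atoms: benzyl bromide, BrCc1ccccc1
Why: Same Williamson O-benzylation; the methyl ester is inert to anhydrous K2CO3; no stereocentre.

Step 3
Reactants: 2 4-[4-(benzyloxy)phenyl]butan-2-one; 4 methyl 3-[4-(benzyloxy)phenyl]propanoate
Product: 7 1,7-bis[4-(benzyloxy)phenyl]heptane-3,5-dione, via kinetic lithium enolate 5 (not isolated), via lithium diketonate 6 (not isolated)
Conditions: LDA (2.1 equiv), THF, −78 °C, then 2 (2.1 equiv), 45 min; then 4 (1.0 equiv), −78 → 0 °C, 2 h; 1 M HCl quench (excess 2 recovered)
Reagents that add atoms: none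
Why: Crossed Claisen condensation: LDA deprotonates the methyl group of 2 kinetically, enolate 5 acylates on the ester carbonyl of 4 with loss of methoxide, and irreversible deprotonation of the β-diketone to chelate 6 (hence two equivalents of enolate) drives the reaction; no stereocentre is formed.

Step 4
Reactants: 7 1,7-bis[4-(benzyloxy)phenyl]heptane-3,5-dione
Product: 9 (3R,5R)-1,7-bis[4-(benzyloxy)phenyl]heptane-3,5-diol, via (R)-hydroxy ketone 8 (not isolated)
Conditions: RuCl2[(R)-BINAP] (1 mol%), H2 (50 atm), MeOH/CH2Cl2 4:1, 50 °C, 48 h; recrystallise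
Reagents that add atoms: none
Why: Noyori asymmetric hydrogenation of a 1,3-diketone: the (R)-BINAP-Ru chelate reduces the first carbonyl to the (R)-hydroxy ketone 8 and the second, hydroxyl-chelated reduction is matched with the catalyst and gives the anti (3R,5R)-diol (the same sense as acetylacetone to (R,R)-pentane-2,4-diol), the minor enantiomer of 8 draining into the separable meso-diol, while aryl benzyl ethers are untouched by Ru/H2.

Step 5
Reactants: 9 (3R,5R)-1,7-bis[4-(benzyloxy)phenyl]heptane-3,5-diol
Product: 11 (3R,5R)-1,7-bis[4-(benzyloxy)phenyl]-5-hydroxyheptan-3-yl acetate, via cyclic orthoacetate 10 (not isolated)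
Conditions: MeC(OMe)3 (2 equiv), PPTS (5 mol%), CH2Cl2, rt, 2 h; then 80% aq. AcOH, 0 °C → rt, 30 min
Reagents that add atoms: trimethyl orthoacetate, CC(OC)(OC)OC; water, O
Why: Acid-catalysed orthoester exchange ties both hydroxyls into one 2-methoxy-1,3-dioxane, and its hydrolysis through the dioxanylium ion and hemi-orthoester can release only a mono-acetate; because the diol is C2-symmetric both ring openings give the same compound, and no bond to a stereocentre is broken.

Step 6
Reactants: 11 (3R,5R)-1,7-bis[4-(benzyloxy)phenyl]-5-hydroxyheptan-3-yl acetate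
Product: 12 (3R,5R)-5-hydroxy-1,7-bis(4-hydroxyphenyl)heptan-3-yl acetate
Conditions: H2 (1 atm), 10% Pd/C, EtOAc, rt, 3 h
Reagents that add atoms: none
Why: Catalytic hydrogenolysis cleaves the two aryl benzyl ethers under neutral conditions; the secondary acetate, the secondary alcohol and both stereocentres (neither benzylic nor allylic) are untouched.

**Compound list**
1 | 4-(4-hydroxyphenyl)butan-2-one (raspberry ketone) | CC(=O)CCc1ccc(O)cc1 | starting material
2 | 4-[4-(benzyloxy)phenyl]butan-2-one | CC(=O)CCc1ccc(OCc2ccccc2)cc1 | intermediate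
3 | methyl 3-(4-hydroxyphenyl)propanoate | COC(=O)CCc1ccc(O)cc1 | starting material
4 | methyl 3-[4-(benzyloxy)phenyl]propanoate | COC(=O)CCc1ccc(OCc2ccccc2)cc1 | intermediate
5 | lithium 4-[4-(benzyloxy)phenyl]but-1-en-2-olate (kinetic enolate of 2) | [Li]OC(=C)CCc1ccc(OCc2ccccc2)cc1 | intermediate (not isolated)
6 | lithium (Z)-1,7-bis[4-(benzyloxy)phenyl]-5-oxohept-3-en-3-olate | [Li]O/C(CCc1ccc(OCc2ccccc2)cc1)=C\C(=O)CCc1ccc(OCc2ccccc2)cc1 | intermediate (not isolated)
7 | 1,7-bis[4-(benzyloxy)phenyl]heptane-3,5-dione | O=C(CCc1ccc(OCc2ccccc2)cc1)CC(=O)CCc1ccc(OCc2ccccc2)cc1 | intermediate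
8 | (5R)-1,7-bis[4-(benzyloxy)phenyl]-5-hydroxyheptan-3-one | O=C(CCc1ccc(OCc2ccccc2)cc1)C[C@H](O)CCc1ccc(OCc2ccccc2)cc1 | intermediate (not isolated)
9 | (3R,5R)-1,7-bis[4-(benzyloxy)phenyl]heptane-3,5-diol | O[C@H](CCc1ccc(OCc2ccccc2)cc1)C[C@H](O)CCc1ccc(OCc2ccccc2)cc1 | intermediate
10 | (4R,6R)-4,6-bis{2-[4-(benzyloxy)phenyl]ethyl}-2-methoxy-2-methyl-1,3-dioxane | COC1(C)O[C@H](CCc2ccc(OCc3ccccc3)cc2)C[C@@H](CCc2ccc(OCc3ccccc3)cc2)O1 | intermediate (not isolated)
11 | (3R,5R)-1,7-bis[4-(benzyloxy)phenyl]-5-hydroxyheptan-3-yl acetate | CC(=O)O[C@H](CCc1ccc(OCc2ccccc2)cc1)C[C@H](O)CCc1ccc(OCc2ccccc2)cc1 | intermediate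
12 | (3R,5R)-5-hydroxy-1,7-bis(4-hydroxyphenyl)heptan-3-yl acetate | CC(=O)O[C@H](CCc1ccc(O)cc1)C[C@H](O)CCc1ccc(O)cc1 | target

**Totals**
Total step count: 6. Longest linear sequence: 5 steps (1 → 2 → 7 → 9 → 11 → 12).

**Steps most likely to fail and their fallbacks**

Step 3 (crossed Claisen). The ketone enolate may acylate the ester sluggishly, and proton transfer during warming can erode regiocontrol and yield. The fallback sets out from 4 (with 2) and comes back at 7, making the same C4-C5 bond as an aldol addition and then adjusting the oxidation level. Ester 4 is reduced with DIBAL-H (CH2Cl2, −78 °C) to 3-[4-(benzyloxy)phenyl]propanal F1. The kinetic enolate 5 (from 2, LDA, THF, −78 °C) adds to it and, after NH4Cl quench, gives racemic 1,7-bis[4-(benzyloxy)phenyl]-5-hydroxyheptan-3-one F2. IBX (EtOAc, 75 °C) oxidises this β-hydroxy ketone to diketone 7, so the temporary stereocentre is of no consequence.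

Step 4 (double asymmetric hydrogenation). The one-pot reduction may stall after the first carbonyl or give too much meso-diol. The fallback sets out from 7 and comes back at 11, so it also bypasses 9 and step 5. The hydrogenation is run mildly (same catalyst, about 4 atm H2, rt) and stopped after one equivalent of H2, and the (R)-hydroxy ketone 8 is isolated. The second stereocentre is then set by substrate control in an Evans-Tishchenko reduction (SmI2 0.3 equiv, MeCHO 8 equiv, THF, −10 °C). The samarium-bound hemiacetal of 8 with acetaldehyde delivers hydride intramolecularly to the ketone, giving the 1,3-anti alcohol and leaving the acetate on the original hydroxyl; by C2 symmetry this mono-acetate is 11.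

Step 5 (mono-acetylation through the orthoester). The anti-diol may close to the cyclic orthoester incompletely, because the dioxane carries one axial substituent. The fallback sets out from 9 and comes back at 11, switching to activation of the diol as a tin acetal. Diol 9 is heated with Bu2SnO (1.05 equiv, toluene, reflux, Dean-Stark) to give (4R,6R)-4,6-bis{2-[4-(benzyloxy)phenyl]ethyl}-2,2-dibutyl-1,3,2-dioxastannane F3. This reacts with exactly one equivalent of acetyl chloride (0 °C) at one Sn-O bond only, and aqueous work-up gives 11.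

**Further compounds**
F1 | step 3 | 3-[4-(benzyloxy)phenyl]propanal | O=CCCc1ccc(OCc2ccccc2)cc1
F2 | step 3 | racemic 1,7-bis[4-(benzyloxy)phenyl]-5-hydroxyheptan-3-one | O=C(CCc1ccc(OCc2ccccc2)cc1)CC(O)CCc1ccc(OCc2ccccc2)cc1
F0 | step 4 | none | none
F3 | step 5 | (4R,6R)-4,6-bis{2-[4-(benzyloxy)phenyl]ethyl}-2,2-dibutyl-1,3,2-dioxastannane | CCCC[Sn]1(CCCC)O[C@H](CCc2ccc(OCc3ccccc3)cc2)C[C@@H](CCc2ccc(OCc3ccccc3)cc2)O1
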